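**Retrosynthetic overview**
1. C–O disconnection at the stereocenter: target ⇒ terminal alkene (undec-10-enyl methoxypyranone) + acetic acid. An enantioselective Markovnikov hydroacetoxylation forms the C–O bond, sets (S) and delivers the acetate directly, with no protecting groups.
2. O–CH3 disconnection: 2-methoxy-4-pyranone ⇒ 4-hydroxy-2-pyranone (O-methylation at the lactone carbonyl oxygen).
3. Ring C–O (lactone) and C5–C6 disconnections: hydroxypyranone ⇒ 3,5-diketo ester ⇒ dianion of methyl 2-ethyl-3-oxopentanoate + dodec-11-enoyl imidazole.
4. Building blocks: keto ester ⇐ methyl 3-oxopentanoate + EtI; dodec-11-enoic acid ⇐ 11-bromoundec-1-ene + CO2.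
5. Ring order: there is one ring, the pyranone, closed in step 3; the side-chain stereocenter is set last.

Target stereochemistry: the single stereocenter is (S), i.e. (2S)-11-(5-ethyl-6-methoxy-3-methyl-4-oxo-4H-pyran-2-yl)undecan-2-yl acetate.

Catalyst Co-1 (new design, used in step 5): the cobalt(II) salen complex of the ligand made from (1R,2R)-cyclohexane-1,2-diamine and two equivalents of 5-tert-butyl-2-hydroxy-3-(2,4,6-triisopropylphenyl)benzaldehyde.

Assumption: the sense of induction of Co-1 cannot be predicted with certainty. The (R,R)-antipode is written as the one giving the (S)-acetate; a calibration run on dodec-1-ene decides, and the (S,S)-antipode is used if it shows the opposite.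

**Step 1**
Reactants: 1 methyl 3-oxopentanoate
Product: 2 methyl 2-ethyl-3-oxopentanoate (racemic)
Conditions: EtI (1.1 equiv), K2CO3 (1.5 equiv), acetone, reflux, 16 h; distil
Reagents that add atoms: iodoethane, CCI
Why: Acetoacetic-ester-type C-alkylation of the doubly activated CH2 with a mild carbonate base gives mainly the mono-ethyl product; its stereocenter is racemic and is erased in step 3.

**Step 2**
Reactants: 3 11-bromoundec-1-ene
Product: 5 dodec-11-enoic acid, via Grignard reagent 4 (not isolated)
Conditions: Mg (1.2 equiv), cat. I2, THF, 40 °C; then CO2, −20 °C → rt; 1 M HCl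
Reagents that add atoms: carbon dioxide, O=C=O
Why: Grignard formation from the primary bromide and carboxylation with CO2 adds the one carbon that becomes C6 of the pyranone; the remote terminal alkene is inert.

**Step 3**
Reactants: 2 methyl 2-ethyl-3-oxopentanoate; 5 dodec-11-enoic acid
Product: 9 3-ethyl-4-hydroxy-5-methyl-6-(undec-10-en-1-yl)-2H-pyran-2-one, via acyl imidazole 6 (not isolated), via dilithio dianion 7 (not isolated), via triketo ester 8 (not isolated)
Conditions: (a) 5, CDI (1.1 equiv), THF, rt, 1 h; (b) 2 (3.0 equiv), LDA (commercial solution, 6.1 equiv), THF, −78 → 0 °C; (c) add (a) to (b), −78 → −20 °C, then 1 M HCl, extract, concentrate; (d) crude, DBU (2 equiv), PhMe, 110 °C; 1 M HCl wash (excess 2 recovered)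
Reagents that add atoms: none
Why: Weiler-type β-keto ester dianion γ-acylation (Claisen C-acylation by the N-acyl imidazole) gives the 3,5-diketo ester, whose C5 enol oxygen then attacks the methyl ester under DBU (lactonisation with loss of methanol) to close the only ring; excess dianion absorbs the acidic protons of imidazole and of 8, and the sp3 stereocenters of 2 and 8 vanish in the hydroxypyranone.

**Step 4**
Reactants: 9 3-ethyl-4-hydroxy-5-methyl-6-(undec-10-en-1-yl)-2H-pyran-2-one
Product: 11 3-ethyl-2-methoxy-5-methyl-6-(undec-10-en-1-yl)-4H-pyran-4-one, via pyrylium triflate 10 (not isolated)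
Conditions: MeOTf (1.5 equiv), CH2Cl2, 0 °C → rt, 12 h; then sat. aq. NaHCO3
Reagents that add atoms: methyl trifluoromethanesulfonate, COS(=O)(=O)C(F)(F)F
Why: Beak-type O-methylation, in which the hard electrophile alkylates the most basic site of the neutral 3,5-dialkyl-4-hydroxy-2-pyranone (the lactone carbonyl oxygen) to give the 4-hydroxy-2-methoxypyrylium salt, which loses a proton on bicarbonate work-up to the 2-methoxy-4-pyranone; the isolated alkene does not react with MeOTf.

**Step 5**
Reactants: 11 3-ethyl-2-methoxy-5-methyl-6-(undec-10-en-1-yl)-4H-pyran-4-one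
Product: 12 (2S)-11-(5-ethyl-6-methoxy-3-methyl-4-oxo-4H-pyran-2-yl)undecan-2-yl acetate (target)
Conditions: (R,R)-Co-1 (5 mol%), N-fluoro-2,4,6-trimethylpyridinium triflate (1.5 equiv), PhSiH3 (1.2 equiv), AcOH (10 equiv), PhCF3, 0 °C, Ar
Reagents that add atoms: acetic acid, CC(=O)O
Why: Proposed new method: an intermolecular, catalyst-controlled enantioselective Markovnikov hydroacetoxylation of an unfunctionalised terminal alkene, in which Co(III)–H (from Co-1, the N–F oxidant and PhSiH3) transfers H• to the terminal CH2 (MHAT, which fixes the regiochemistry and creates the CH3), the secondary radical is captured as sec-alkyl–Co(III) and oxidised to alkyl–Co(IV), and acetic acid displaces cobalt from the back side (SN2, inversion) to form the C–O bond; the two Co–C epimers interconvert by reversible Co–C homolysis, so the aryl-walled pocket of Co-1 (long chain leaves through the open quadrant, methyl sits in the narrow slot) can channel the material to the (S)-acetate in a dynamic kinetic sense, while the tetrasubstituted, electron-poor pyranone C=C bonds do not accept H• from Co–H; the closest known reaction type is the Co(salen)/silane/N-fluoropyridinium radical-polar-crossover hydroalkoxylation and hydroacyloxylation of alkenes (Mukaiyama/Shigehisa type), which to my knowledge is enantioselective mainly in ring-forming cases and has not been shown to distinguish methyl from a long n-alkyl chain at an unactivated secondary carbon.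

**Compound list**
1 | methyl 3-oxopentanoate | CCC(=O)CC(=O)OC | starting material
2 | methyl 2-ethyl-3-oxopentanoate (racemic) | CCC(=O)C(CC)C(=O)OC | intermediate
3 | 11-bromoundec-1-ene | C=CCCCCCCCCCBr | starting material
4 | undec-10-en-1-ylmagnesium bromide (Grignard reagent) | C=CCCCCCCCCC[Mg]Br | intermediate
5 | dodec-11-enoic acid | C=CCCCCCCCCCC(=O)O | intermediate
6 | 1-(imidazol-1-yl)dodec-11-en-1-one (acyl imidazole) | C=CCCCCCCCCCC(=O)n1ccnc1 | intermediate
7 | dilithium bis-enolate (dianion) of methyl 2-ethyl-3-oxopentanoate | [Li+].[Li+].CC=C([O-])C(CC)=C([O-])OC | intermediate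
8 | methyl 2-ethyl-4-methyl-3,5-dioxohexadec-15-enoate (triketo ester, diastereomer/tautomer mixture) | C=CCCCCCCCCCC(=O)C(C)C(=O)C(CC)C(=O)OC | intermediate
9 | 3-ethyl-4-hydroxy-5-methyl-6-(undec-10-en-1-yl)-2H-pyran-2-one | CCc1c(O)c(C)c(CCCCCCCCCC=C)oc1=O | intermediate
10 | 3-ethyl-4-hydroxy-2-methoxy-5-methyl-6-(undec-10-en-1-yl)pyrylium trifluoromethanesulfonate | CCc1c(OC)[o+]c(CCCCCCCCCC=C)c(C)c1O.[O-]S(=O)(=O)C(F)(F)F | intermediate
11 | 3-ethyl-2-methoxy-5-methyl-6-(undec-10-en-1-yl)-4H-pyran-4-one | CCc1c(OC)oc(CCCCCCCCCC=C)c(C)c1=O | intermediate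
12 | (2S)-11-(5-ethyl-6-methoxy-3-methyl-4-oxo-4H-pyran-2-yl)undecan-2-yl acetate | CCc1c(OC)oc(CCCCCCCCC[C@H](C)OC(C)=O)c(C)c1=O | target

**Step count**
Total steps: 5. Longest linear sequence: 4 (step 1 or step 2, then steps 3, 4, 5).

**Three steps most likely to fail**

Step 5 (proposed new step). The main uncertainty is the enantioselectivity, because the catalyst must tell a methyl group from an n-alkyl chain at an unactivated secondary carbon. Side reactions to watch are Co–H alkene isomerisation, hydrofluorination and reduction to the alkane. The product is an oil, so a moderate ee cannot easily be upgraded. The fallback uses known chemistry, sets out from 11 and comes back at 12. Tsuji–Wacker oxidation of 11 (PdCl2 10 mol%, CuCl, O2, DMF/H2O, rt) gives the methyl ketone 3-ethyl-2-methoxy-5-methyl-6-(10-oxoundecyl)-4H-pyran-4-one F1. A Prelog-selective alcohol dehydrogenase (for example Rhodococcus ruber ADH-A or an (S)-selective ketoreductase; NAD(P)H, iPrOH, phosphate buffer pH 7 with a co-solvent, 30 °C) reduces F1 to 3-ethyl-6-[(10S)-10-hydroxyundecyl]-2-methoxy-5-methyl-4H-pyran-4-one F2. Acetylation (Ac2O, pyridine, cat. DMAP, CH2Cl2, rt) then gives 12.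

Step 3. The dianion can be quenched by imidazole and by the acidic product 8, O-acylation can compete, and the telescoped cyclisation runs on crude material. The fallback replaces the Claisen acylation by an aldol/oxidation sequence; it sets out from 3 and 2 and comes back at 9. The Grignard reagent 4 is formylated with DMF (THF, 0 °C; aq. HCl) to dodec-11-enal F3. The dianion 7 (from 2, LDA, THF, −78 °C) adds to F3 to give methyl 2-ethyl-5-hydroxy-4-methyl-3-oxohexadec-15-enoate F4. Dess–Martin periodinane (CH2Cl2, rt) oxidises F4 to 8, now isolated, and DBU in toluene at reflux closes 8 to 9.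

Step 4. Methylation may also give the isomeric 4-methoxy-2-pyranone, which would have to be separated. The fallback avoids the hydroxypyranone altogether; it sets out from 8 and comes back at 11. Step 3 is stopped after the acidic quench and 8 is isolated. Cyclodehydration of 8 with Ph3P/CCl4 (THF, rt → 50 °C), a known way to turn β,δ-diketo esters into α-methoxy-γ-pyranones with retention of the ester methoxy group, gives 11 directly and bypasses 9 and 10 (no new compound, F0).

**Further compounds**
F1 | step 5 | 3-ethyl-2-methoxy-5-methyl-6-(10-oxoundecyl)-4H-pyran-4-one | CCc1c(OC)oc(CCCCCCCCCC(C)=O)c(C)c1=O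
F2 | step 5 | 3-ethyl-6-[(10S)-10-hydroxyundecyl]-2-methoxy-5-methyl-4H-pyran-4-one | CCc1c(OC)oc(CCCCCCCCC[C@H](C)O)c(C)c1=O
F3 | step 3 | dodec-11-enal | C=CCCCCCCCCCC=O
F4 | step 3 | methyl 2-ethyl-5-hydroxy-4-methyl-3-oxohexadec-15-enoate | C=CCCCCCCCCCC(O)C(C)C(=O)C(CC)C(=O)OC
F0 | step 4 | none | none
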